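About 29.5 turnovers per catalyst in 50 h is the count I commit to for gamma, where N is target formed per catalyst charged. You asked for a quick number, and this is how I reach mine.

| flask | starting material | second substrate | reagent | free catalyst | added ligand | remark | time |
|---|---|---|---|---|---|---|---|
| blue | 37 mM | 45 mM | 49.5 mM | 0.90 mM | 3.9 mM | run made earlier |  |
| green | 76 mM | 45 mM | 49.5 mM | 0.90 mM | 3.9 mM | run made earlier |  |
| gamma | 100 mM | 45.0 mM | 49.5 mM | 0.90 mM | 3.9 mM |  | 50 h |
| epsilon | 45 mM | 45.0 mM | 49.5 mM | 0.90 mM | 3.9 mM |  | 50 h |

| run | time / h | target / % |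
|---|---|---|
| blue | 4.00 | 8.2 |
| blue | 6.00 | 11.9 |
| blue | 10.0 | 18.8 |
| blue | 15.0 | 26.9 |
| blue | 20.0 | 34.5 |
| blue | 30.0 | 47.9 |
| blue | 48.0 | 63.8 |
| green | 8.00 | 7.9 |
| green | 15.0 | 13.8 |
| green | 20.0 | 18.1 |
| green | 30.0 | 24.6 |
| green | 40.0 | 30.4 |
| green | 48.0 | 34.0 |

(each reading ± 0.3 percentage points)

- a reading or a percentage of target counts all its forms, free or not

- which of the two ends with the higher amount of target, in percent of the starting material charged ("neither" if they lie within 2 percentage points) (gamma / epsilon / neither)
- target at the end, in percent of the starting material charged, gamma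
- target at the end, in percent of the starting material charged, epsilon

Blue starts at 0.758 mM h⁻¹ and green at 0.751 mM h⁻¹, although green holds twice the starting material, so I treat the early rate as zero order in it. The runs never vary the reagent, so I assume that each turnover uses one reagent and that the rate follows the reagent remaining, which is pseudo-first-order. Green's last reading gives λ = 0.0154 h⁻¹, the turnover constant: the fraction of remaining reagent used per hour at this catalyst charge.

Gamma charges more starting material than green, so I keep λ and get 26.6 mM of target, or 26.6% of its charge. Blue gives 0.0135 h⁻¹. Interpolating linearly in the charge, epsilon gets 0.0139 h⁻¹, hence 24.8 mM of target, or 55.1%.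

The forecast says epsilon, with 55% against 27% for gamma, holding that “the rate is nearly zero order in it”; it reckons the decay on the second substrate, I on the reagent.

The flask gives 26.9% for gamma and 55.9% for epsilon, so epsilon ends higher. At the end of gamma the reagent stands at 43% of its charge and the second substrate at 97%. At 25.0 h, λ gives 15.8% of gamma's charge, and the flask holds 16.4%.

    second substrate + free catalyst ⇌ catalyst intermediate B (K = 290 M⁻¹, k = 0.880 M⁻¹ min⁻¹)
    reagent + catalyst intermediate A → free catalyst + target (k = 0.310 M⁻¹ min⁻¹)
    free catalyst + target ⇌ idle complex A, settled at all times (K = 33.0 M⁻¹)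
    reagent + catalyst intermediate B → free catalyst + second product (k = 3.60 M⁻¹ min⁻¹)
    starting material + free catalyst ⇌ catalyst intermediate A (K = 1200 M⁻¹, k = 35.0 M⁻¹ min⁻¹)
    free catalyst + added ligand ⇌ idle complex B (K = 1100 M⁻¹, k = 0.230 M⁻¹ min⁻¹)

Now take epsilon with 0.36 mM of free catalyst. Green's λ, scaled by the catalyst charge, gives 29.1%; the flask gives 28.9%.

All runs are simulated with constants of no real substance, and the scatter is random.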